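**Plan**
The last cut removes the =C(CH3)2 ends of the three CH2–CH=C(CH3)2 chains on C6 and C8 (ring A) and C5' (ring B). Each chain is an allyl group with a different alkene terminus, so the precursor is the triallyl flavanone plus 2-methylbut-2-ene.
Earlier cuts are O1–C2 (oxa-Michael), C2–C3 (Claisen–Schmidt) and the three aryl–CH2 bonds, which go back to O-allyl ethers through aromatic Claisen shifts.
Forward, the ring A ketone comes from phloroacetophenone (bis-O-allylation, double Claisen, bis-MOM). The ring B aldehyde comes from 3,4-dihydroxybenzaldehyde (4-O-allyl, 3-O-MOM, Claisen, O-methylation).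
Rings A and B are bought as arenes. After the condensation, ring C closes by addition of the single free 2'-OH to the enone.
C2, the only stereocentre, forms as a racemate and becomes 2S by kinetic resolution. Asymmetric transfer hydrogenation with the (R,R)-Ru–TsDPEN catalyst removes the 2R ketone as the cis-flavan-4-ol.
Acid then removes the three MOM groups while the side chains next to the C5 and C7 phenols are still acid-stable allyl groups, and a neutral metathesis ends the route.

Key step: step 12

Remark: the [C@@H] atom of the given SMILES is C2 with S configuration (O1 > C1' > C3 > H); commercial phloroacetophenone hydrate is dried before use.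

**Step 1**
Reactants: 1 2',4',6'-trihydroxyacetophenone; 2 allyl bromide (2 equiv)
Product: 3 1-[2,4-bis(allyloxy)-6-hydroxyphenyl]ethanone
Conditions: K2CO3, acetone, reflux
Reagents that add atoms: none
Why: Williamson etherification in which the weak base and two equivalents of halide alkylate the 4-OH and one ortho OH, while the remaining ortho OH is hydrogen-bonded to the acetyl oxygen and stays free.

**Step 2**
Reactants: 3 1-[2,4-bis(allyloxy)-6-hydroxyphenyl]ethanone
Product: 4 1-(3,5-diallyl-2,4,6-trihydroxyphenyl)ethanone
Conditions: PhNEt2, 200 °C, Ar
Reagents that add atoms: none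
Why: Twofold aromatic Claisen rearrangement in which C3 and C5 are the only open ring positions, so every order of ortho shifts (or ortho shift then Cope shift to para) converges on the same symmetric product, and an unsubstituted allyl group cannot give a branched isomer.

**Step 3**
Reactants: 4 1-(3,5-diallyl-2,4,6-trihydroxyphenyl)ethanone
Product: 5 1-[3,5-diallyl-2-hydroxy-4,6-bis(methoxymethoxy)phenyl]ethanone
Conditions: MOMCl (2.2 equiv), K2CO3, acetone, 0 °C to rt
Reagents that add atoms: chloromethyl methyl ether, COCCl
Why: Selective O-alkylation in which the acidic 4-OH and one of the two equivalent ortho OH groups react, after which the last OH is chelated to the carbonyl and stays free for the later ring closure.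

**Step 4**
Reactants: 6 3,4-dihydroxybenzaldehyde; 2 allyl bromide (1 equiv)
Product: 7 4-(allyloxy)-3-hydroxybenzaldehyde
Conditions: NaHCO3, DMF, 40 °C
Reagents that add atoms: none
Why: Regioselective Williamson monoalkylation, because the 4-OH para to the formyl group is clearly the more acidic phenol and hydrogen carbonate ionises only that site.

**Step 5**
Reactants: 7 4-(allyloxy)-3-hydroxybenzaldehyde
Product: 8 4-(allyloxy)-3-(methoxymethoxy)benzaldehyde
Conditions: MOMCl, K2CO3, acetone, rt
Reagents that add atoms: chloromethyl methyl ether, COCCl
Why: Standard MOM protection of the remaining phenol, placed before the thermal step so that the next free OH to appear can only be the one that must carry the methyl group.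

**Step 6**
Reactants: 8 4-(allyloxy)-3-(methoxymethoxy)benzaldehyde
Product: 9 3-allyl-4-hydroxy-5-(methoxymethoxy)benzaldehyde
Conditions: PhNEt2, 195 °C, Ar
Reagents that add atoms: none
Why: Aromatic Claisen rearrangement of the O-allylvanillin type, in which one ortho carbon bears the OMOM group, so the allyl group can only move to the unsubstituted ortho carbon and releases the 4-OH.

**Step 7**
Reactants: 9 3-allyl-4-hydroxy-5-(methoxymethoxy)benzaldehyde
Product: 10 3-allyl-4-methoxy-5-(methoxymethoxy)benzaldehyde
Conditions: MeI, K2CO3, DMF, rt
Reagents that add atoms: iodomethane, CI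
Why: Williamson methylation of the only free, acidic phenol fixes the ring B pattern (4'-OMe, protected 3'-O, 5'-allyl) without any regiochemical choice.

**Step 8**
Reactants: 5 1-[3,5-diallyl-2-hydroxy-4,6-bis(methoxymethoxy)phenyl]ethanone; 10 3-allyl-4-methoxy-5-(methoxymethoxy)benzaldehyde
Product: 11 (E)-1-[3,5-diallyl-2-hydroxy-4,6-bis(methoxymethoxy)phenyl]-3-[3-allyl-4-methoxy-5-(methoxymethoxy)phenyl]prop-2-en-1-one
Conditions: KOH, EtOH–H2O, 0 °C to rt
Reagents that add atoms: none
Why: Claisen–Schmidt condensation in which the methyl ketone enolate adds to the non-enolisable aldehyde and E1cB loss of water gives the E-enone, with MOM ethers stable to base and unconjugated allyl groups not migrating at room temperature.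

**Step 9**
Reactants: 11 the E-chalcone
Product: 12 (±)-6,8-diallyl-2-[3-allyl-4-methoxy-5-(methoxymethoxy)phenyl]-5,7-bis(methoxymethoxy)chroman-4-one
Conditions: NaOAc, EtOH, reflux
Reagents that add atoms: none
Why: Base-mediated intramolecular oxa-Michael addition (6-endo-trig) of the single free 2'-OH closes ring C and creates C2 as a racemate, and because this is an equilibrium, unreacted 11 is recovered and resubmitted.

**Step 10**
Reactants: 12 the racemic tris-MOM triallyl flavanone
Product: 13 (2S)-6,8-diallyl-2-[3-allyl-4-methoxy-5-(methoxymethoxy)phenyl]-5,7-bis(methoxymethoxy)chroman-4-one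
Conditions: RuCl(p-cymene)[(R,R)-TsDPEN] (2 mol%), HCO2H–Et3N (5:2), EtOAc, rt, stopped just past half conversion (chiral HPLC control), chromatography
Reagents that add atoms: none
Why: Kinetic resolution of a racemic flavanone by asymmetric transfer hydrogenation, in which the (R,R)-catalyst builds a 4R carbinol that matches only the 2R ketone (cis-2,4 alcohol with equatorial aryl), so the 2S ketone stays behind and is separated from the more polar alcohol, while the coordinatively saturated Ru–H leaves the allyl groups alone.

**Step 11**
Reactants: 13 the (2S)-tris-MOM triallyl flavanone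
Product: 14 (2S)-6,8-diallyl-2-(3-allyl-5-hydroxy-4-methoxyphenyl)-5,7-dihydroxychroman-4-one
Conditions: conc. HCl (cat.), MeOH, 45 °C
Reagents that add atoms: none
Why: Acid-catalysed acetal solvolysis removes all three MOM groups, terminal allyl groups are not protonated under these conditions so no chroman or dihydrobenzofuran should form, and C2 should hold because opening of the flavanone ring needs base.

**Step 12**
Reactants: 14 (2S)-6,8-diallyl-2-(3-allyl-5-hydroxy-4-methoxyphenyl)-5,7-dihydroxychroman-4-one; 15 2-methylbut-2-ene (large excess, 3 equiv consumed)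
Product: 16 isoamoritin, (2S)-5,7-dihydroxy-2-[3-hydroxy-4-methoxy-5-(3-methylbut-2-enyl)phenyl]-6,8-bis(3-methylbut-2-enyl)chroman-4-one
Conditions: (H2IMes)(PCy3)Cl2Ru=CHPh (10 mol%, two portions), 1,4-benzoquinone (20 mol%), 15–CH2Cl2 (1:1), sealed tube, 40 °C; then DMSO, SiO2
Reagents that add atoms: none
Why: Olefin cross-metathesis through ruthenacyclobutanes: the alkylidene engages each monosubstituted alkene of 14, the metallacycle formed with 15 cycloreverts to the ArCH2CH=C(CH3)2 unit and a ruthenium ethylidene, and the ethylidene carries off the =CH2 end of the next allyl group as propene. The closest known reaction type is the conversion of allylarenes and ortho-allylphenols into prenylarenes with 2-methylbut-2-ene, here run at three sites of one molecule. No ring closes, because the C6 and C8 chains are meta to each other and could only give a prohibitively strained bridged ring and the C5' chain is remote, while homodimers and crotyl intermediates are 1,2-disubstituted alkenes that stay active and are driven onward by the excess of 15. No stereocentre is made, and C2 is untouched because the medium is neutral and aprotic. The step needs terminal over trisubstituted alkene selectivity and exchange over allyl-to-propenyl migration; the bulk of each finished prenyl terminus takes that chain out of the cycle, and catalytic benzoquinone intercepts ruthenium hydrides. Free phenols and the chelated 5-OH/C4=O unit are tolerated by this catalyst class.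

**Compound list**
1 | 2',4',6'-trihydroxyacetophenone | CC(=O)c1c(O)cc(O)cc1O | starting material
2 | allyl bromide | C=CCBr | starting material
3 | 1-[2,4-bis(allyloxy)-6-hydroxyphenyl]ethanone | CC(=O)c1c(O)cc(OCC=C)cc1OCC=C | intermediate
4 | 1-(3,5-diallyl-2,4,6-trihydroxyphenyl)ethanone | CC(=O)c1c(O)c(CC=C)c(O)c(CC=C)c1O | intermediate
5 | 1-[3,5-diallyl-2-hydroxy-4,6-bis(methoxymethoxy)phenyl]ethanone | CC(=O)c1c(O)c(CC=C)c(OCOC)c(CC=C)c1OCOC | intermediate
6 | 3,4-dihydroxybenzaldehyde | O=Cc1ccc(O)c(O)c1 | starting material
7 | 4-(allyloxy)-3-hydroxybenzaldehyde | O=Cc1ccc(OCC=C)c(O)c1 | intermediate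
8 | 4-(allyloxy)-3-(methoxymethoxy)benzaldehyde | O=Cc1ccc(OCC=C)c(OCOC)c1 | intermediate
9 | 3-allyl-4-hydroxy-5-(methoxymethoxy)benzaldehyde | O=Cc1cc(CC=C)c(O)c(OCOC)c1 | intermediate
10 | 3-allyl-4-methoxy-5-(methoxymethoxy)benzaldehyde | O=Cc1cc(CC=C)c(OC)c(OCOC)c1 | intermediate
11 | (E)-1-[3,5-diallyl-2-hydroxy-4,6-bis(methoxymethoxy)phenyl]-3-[3-allyl-4-methoxy-5-(methoxymethoxy)phenyl]prop-2-en-1-one | COc1c(OCOC)cc(/C=C/C(=O)c2c(O)c(CC=C)c(OCOC)c(CC=C)c2OCOC)cc1CC=C | intermediate
12 | (±)-6,8-diallyl-2-[3-allyl-4-methoxy-5-(methoxymethoxy)phenyl]-5,7-bis(methoxymethoxy)chroman-4-one (racemate) | COc1c(OCOC)cc(C2CC(=O)c3c(OCOC)c(CC=C)c(OCOC)c(CC=C)c3O2)cc1CC=C | intermediate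
13 | (2S)-6,8-diallyl-2-[3-allyl-4-methoxy-5-(methoxymethoxy)phenyl]-5,7-bis(methoxymethoxy)chroman-4-one | COc1c(OCOC)cc([C@@H]2CC(=O)c3c(OCOC)c(CC=C)c(OCOC)c(CC=C)c3O2)cc1CC=C | intermediate
14 | (2S)-6,8-diallyl-2-(3-allyl-5-hydroxy-4-methoxyphenyl)-5,7-dihydroxychroman-4-one | COc1c(O)cc([C@@H]2CC(=O)c3c(O)c(CC=C)c(O)c(CC=C)c3O2)cc1CC=C | intermediate
15 | 2-methylbut-2-ene | CC=C(C)C | starting material
16 | isoamoritin | COc1c(O)cc([C@@H]2CC(=O)c3c(O)c(CC=C(C)C)c(O)c(CC=C(C)C)c3O2)cc1CC=C(C)C | target

**Step count**
Total steps: 12. Longest linear sequence: 9 (steps 4 to 12, from 6 to 16).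

**Steps most likely to fail**

Step 12, the threefold metathesis. The exchange may stall with some chains still at the allyl or crotyl stage. The double bonds may migrate into conjugation under the action of ruthenium hydrides. The catalyst may also be tied up by the free phenols and the chelating 5-OH/carbonyl pair. The fallback moves the metathesis one stage earlier, to a substrate with no acidic OH. It sets out from 13, which is treated with 15 and the same class of ruthenium alkylidene to give (2S)-tris-O-methoxymethyl-isoamoritin F1. A short solvolysis of the three acetals in dilute methanolic HCl at or below room temperature then comes back to the route at 16. This accepts the known risk that a prenyl group cyclises onto a phenol as it is unmasked, so it is the second choice.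

Step 10, the kinetic resolution. Hydride transfer may be slow or discriminate poorly because the carbonyl is flanked by the 5-OMOM group. The recovered ketone would then reach high enantiomeric purity only at impractically high conversion. In the fallback C2 is built rather than resolved, setting out from 5 and 10.
- Ketone 5 is silylated twice (TMSOTf, Et3N, CH2Cl2, 0 °C) to the aryl silyl ether/silyl enol ether 1-[3,5-diallyl-4,6-bis(methoxymethoxy)-2-(trimethylsilyloxy)phenyl]vinyl trimethylsilyl ether F2.
- An enantioselective Mukaiyama aldol addition of F2 to 10 follows, under an N-tosyltryptophan-derived oxazaborolidinone (EtCN, −78 °C, antipode chosen for the R carbinol). Mild acidic desilylation should then give (3R)-1-[3,5-diallyl-2-hydroxy-4,6-bis(methoxymethoxy)phenyl]-3-[3-allyl-4-methoxy-5-(methoxymethoxy)phenyl]-3-hydroxypropan-1-one F3.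
- An intramolecular Mitsunobu etherification (PPh3, DIAD, toluene, 0 °C) lets the 2'-OH displace the activated benzylic oxygen with inversion and comes back to the route at 13.

Step 2, the double Claisen shift. At 200 °C the electron-rich product may degrade, the second shift may remain incomplete, or an ortho-allylphenol may cyclise further to a dihydrobenzofuran. The fallback uses direct C-allylation of the phloroglucinol nucleus. It sets out from 1, which is treated with 2 (2 equiv) in cold aqueous KOH. This is the ambident-phenolate C-alkylation used for 3,5-dialkylated acylphloroglucinols. Mono- and geminally allylated material is removed by chromatography, and the sequence comes back to the route at 4, skipping 3. This detour makes no compound outside the list (F0).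

**Further compounds**
F1 | step 12 | (2S)-5,7-bis(methoxymethoxy)-2-[4-methoxy-3-(methoxymethoxy)-5-(3-methylbut-2-enyl)phenyl]-6,8-bis(3-methylbut-2-enyl)chroman-4-one | COc1c(OCOC)cc([C@@H]2CC(=O)c3c(OCOC)c(CC=C(C)C)c(OCOC)c(CC=C(C)C)c3O2)cc1CC=C(C)C
F2 | step 10 | 1-[3,5-diallyl-4,6-bis(methoxymethoxy)-2-(trimethylsilyloxy)phenyl]vinyl trimethylsilyl ether | C=C(O[Si](C)(C)C)c1c(O[Si](C)(C)C)c(CC=C)c(OCOC)c(CC=C)c1OCOC
F3 | step 10 | (3R)-1-[3,5-diallyl-2-hydroxy-4,6-bis(methoxymethoxy)phenyl]-3-[3-allyl-4-methoxy-5-(methoxymethoxy)phenyl]-3-hydroxypropan-1-one | COc1c(OCOC)cc([C@H](O)CC(=O)c2c(O)c(CC=C)c(OCOC)c(CC=C)c2OCOC)cc1CC=C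
F0 | step 2 | none | none
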